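(The earlier runs and the new flask come from a simulation for substances that don't exist; scatter was added.)

One free enzyme in north, north-west or north-east faces 10000 substrate, so the first thing to ask is how many turns one enzyme reaches. I call this the turnover count N (the turnover number): target made per free enzyme charged, N = y·c_A/c_E, where y is the target fraction and c_A and c_E are the charges of substrate and free enzyme.

| setting | Monday's | Sunday's | north | north-west | north-east |
|---|---|---|---|---|---|
| substrate | 0.20 M | 0.20 M | 0.20 M | 0.20 M | 0.20 M |
| free enzyme | 10 µM | 40 µM | 20 µM | 20 µM | 20 µM |
| temperature | 32 °C | 44 °C | 37 °C | 52 °C |  |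
| remark | run made earlier | run made earlier |  |  | at 52 °C until 1.5 h, from then on at 37 °C |
| time |  |  | 8.0 h | 8.0 h | 8.0 h |

- Monday's (time / h: target / %, substrate / %): 1.50: 7.4, 65.7; 3.00: 10.8, 44.8; 5.00: 12.9, 28.0; 6.00: 13.8, 22.8; 8.00: 14.9, 14.6
- Sunday's (time / h: target / %, substrate / %): 1.50: 36.7, 8.4; 3.00: 38.4, 0.6; 5.00: 39.0, 0.1; 6.00: 39.7, 0.6; 8.00: 39.0, 0

(scatter of a reading: 0.3 percentage points)

- percentages count the substrate that a species holds: one homo dimer or side product counts as two
- reactions considered so far: free enzyme -> unfolded enzyme; substrate + free enzyme <-> complex; complex -> free enzyme + target; 2 substrate -> homo dimer; substrate + target -> side product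

- which flask leads in amount of target, in percent of the substrate charged ("all alike" within 1.5 percentage points) (north / north-west / north-east / all alike)
- how much target is there at the end, in percent of the substrate charged: north
- how much target is there at the end, in percent of the substrate charged: north-west
- how much target is there at the end, in percent of the substrate charged: north-east

The last readings give

N_M = 2980 (Monday's), N_S = 1950 (Sunday's).

My first objection is that Monday's run still holds 14.6% of its substrate, so its count is unfinished. But that reading is taken at 8.00 h, and the asked time is 8.0 h, so it is the count I need. Taking ln N as linear in temperature, for north I get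

N = N_M·(N_S/N_M)^((T−T_M)/(T_S−T_M)) = 2500, so y = N·c_E/c_A = 25.0%.

The second objection is that the two runs differ in enzyme as well as temperature. If I read the fall against the enzyme charge instead, the same interpolation in ln c_E gives

N = 2410, so y = 24.1%,

and north barely moves. For north-west the objection stands, since that enzyme reading would keep 24.1%, and 52 °C also lies beyond 44 °C. The list of reactions holds an unfolding of free enzyme, so I commit to the temperature reading, which gives the turnover count at 52 °C:

N = 1470, so y = 14.7%.

Sunday's substrate stood at 8.4% by 1.50 h, so I expect cooling at 1.5 h to find a small remainder, and I set north-east close to north-west.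

The forecast, reasoning that “Target formation per substrate scales with enzyme”, names north as leader with 26%, 14% and 14.5%, against my 25.0% for north and 14.7% for north-west.

The flasks give 26.9% in north, 9.91% in north-west and 13.9% in north-east, so north leads.

    free enzyme → unfolded enzyme (k = 3.70 × 10⁻⁶ s⁻¹, Ea = 252 kJ mol⁻¹)
    substrate + free enzyme ⇌ complex (K = 3.60 L mol⁻¹, k = 81.0 L mol⁻¹ s⁻¹, Ea = 51.0 kJ mol⁻¹, ΔH = 1.00 kJ mol⁻¹)
    complex → free enzyme + target (k = 1.50 s⁻¹, Ea = 69.0 kJ mol⁻¹)
    2 substrate → homo dimer (k = 2.60 × 10⁻⁴ L mol⁻¹ s⁻¹, Ea = 81.0 kJ mol⁻¹)
    substrate + target → side product (k = 0.00110 L mol⁻¹ s⁻¹, Ea = 71.0 kJ mol⁻¹)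
    (constants at 37 °C)

North-west's count comes to 991, below my 1470. The largest single effect on north-west's target is the undoing of complex: with that undoing taken away, the flask ends at 54.1%. Part of the heat's damage is the unfolding of free enzyme: with the temperature's effect on that step taken away, the gap between north-west and north shrinks from 17 percentage points to 0.71 points. In the neighbour of north-west charged with 8.0 × 10⁻⁵ M of free enzyme, 1470 gives 58.8%, and that flask holds 49.0%, a count of 1230.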